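**Strategy.** The route rests on disconnecting the angular methyl C15 from C10 and hiding it as the CH2 of a cyclopropane spanning the ring A/ring B fusion bond C5–C10. The feature exploited is that C15 on C10 and the oxygenated C11 on C9 lie on the same face of ring B, so the C11 hydroxyl can steer an iodomethylzinc carbenoid onto the C5=C10 alkene of a Birch-derived, C7-ketalised bicyclic homoallylic alcohol. In one operation this forms C10–C15, the temporary C5–C15 bond, the three-membered ring and both ring-fusion stereocentres. Acid later cuts C5–C15 through the C7 ketone, leaving C15 as the methyl group.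

Key step: step 9

**Remarks on the chemistry**
- Numbering: drimane numbering is used for all bicyclic compounds (ring A = C1–C5 and C10 with the gem-dimethyl group on C4; ring B = C5–C10; C12 on C8, C11 on C9, C15 on C10); β is the face that carries C15 in the target.
- Enzyme for step 7: the lipase is one that acylates the (S)-alcohol faster, so the wanted (R)-alcohol is recovered unreacted.
- Assumption for step 8: protonation at C8 is taken to be unselective, so compounds 12–14 are C8 epimer pairs (C8 left open in their SMILES); this is harmless because C8 equilibrates next to the ketone in step 10 and becomes sp2 in step 15.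

**Route**

Step 1
Reactants: 1 methyl 3-methoxy-2-methylbenzoate
Product: 2 methyl 6-bromo-3-methoxy-2-methylbenzoate
Conditions: Br2, AcOH, rt
Reagents that add atoms: bromine, BrBr
Why: Electrophilic aromatic bromination should occur para to the methoxy group (the future C10), the position most strongly activated by oxygen, which places a halide next to the ester for the coupling.

Step 2
Reactants: 2 methyl 6-bromo-3-methoxy-2-methylbenzoate, 3 5-bromo-2-methylpent-2-ene
Product: 5 methyl 3-methoxy-2-methyl-6-(4-methylpent-3-en-1-yl)benzoate, via homoprenylzinc bromide 4 (not isolated)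
Conditions: 3, Zn dust, LiCl, THF, 40 °C; then 2, Pd(OAc)2 (2 mol %), 2-dicyclohexylphosphino-2',6'-dimethoxybiphenyl (4 mol %), THF, 50 °C
Reagents that add atoms: none
Why: Negishi coupling of a primary alkylzinc halide with an aryl bromide is reliable with a bulky biarylphosphine that makes reductive elimination faster than β-hydride elimination, and the ester is inert to the organozinc reagent.

Step 3
Reactants: 5 methyl 3-methoxy-2-methyl-6-(4-methylpent-3-en-1-yl)benzoate
Product: 6 methyl 3-methoxy-2,5,5-trimethyl-5,6,7,8-tetrahydronaphthalene-1-carboxylate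
Conditions: MeSO3H, CH2Cl2, 0 °C to rt
Reagents that add atoms: none
Why: Protonation of the trisubstituted alkene gives a tertiary cation that closes ring A by intramolecular Friedel–Crafts alkylation at the only free position ortho to the tether (para to the ring methyl), which puts the gem-dimethyl carbon C4 on the future C5.

Step 4
Reactants: 6 methyl 3-methoxy-2,5,5-trimethyl-5,6,7,8-tetrahydronaphthalene-1-carboxylate
Product: 7 3-methoxy-2,5,5-trimethyl-5,6,7,8-tetrahydronaphthalene-1-carboxylic acid
Conditions: KOt-Bu, H2O (2:1), THF, rt to 50 °C; then 1 M HCl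
Reagents that add atoms: water, O
Why: Hydroxide generated from KOt-Bu and a limited amount of water in an aprotic solvent is poorly solvated and reactive enough for acyl substitution at the doubly ortho-substituted ester, which ordinary aqueous saponification would attack only slowly.

Step 5
Reactants: 7 3-methoxy-2,5,5-trimethyl-5,6,7,8-tetrahydronaphthalene-1-carboxylic acid
Product: 9 racemic 3-methoxy-2,5,5-trimethyl-1,4,5,6,7,8-hexahydronaphthalene-1-carboxylic acid, via dilithium carboxylate dianion 8 (not isolated)
Conditions: Li, NH3(l), THF, t-BuOH, −78 °C; then solid NH4Cl; NaH2PO4 buffer (pH about 5), 0 °C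
Reagents that add atoms: none
Why: Birch reduction of the benzoate salt adds hydrogen at the carboxyl-bearing carbon C9 and at the unsubstituted para carbon C6, the pattern favoured by both the carboxylate and the meta-methoxy group, and C-protonation of the dianion on quenching leaves the skipped C5=C10 and C7=C8 alkenes and a racemic C9 centre.

Step 6
Reactants: 9 racemic 3-methoxy-2,5,5-trimethyl-1,4,5,6,7,8-hexahydronaphthalene-1-carboxylic acid
Product: 10 racemic (3-methoxy-2,5,5-trimethyl-1,4,5,6,7,8-hexahydronaphthalen-1-yl)methanol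
Conditions: LiAlH4, THF, 0 °C to reflux; aqueous NaOH work-up
Reagents that add atoms: none
Why: LiAlH4 reduces the carboxylic acid to the primary alcohol C11 and leaves the isolated alkenes and the base-stable enol ether untouched.

Step 7
Reactants: 10 racemic (3-methoxy-2,5,5-trimethyl-1,4,5,6,7,8-hexahydronaphthalen-1-yl)methanol
Product: 11 [(1R)-3-methoxy-2,5,5-trimethyl-1,4,5,6,7,8-hexahydronaphthalen-1-yl]methanol
Conditions: lipase (immobilised, chosen by screening to leave 11 unreacted), vinyl acetate, t-BuOMe, 30 °C, run slightly past half conversion; chromatography on Et3N-deactivated silica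
Reagents that add atoms: none
Why: Lipase-catalysed transesterification is a kinetic resolution in which the enzyme should acylate one enantiomer of the β-branched primary alcohol faster, so that the unreacted alcohol is recovered with the C9 configuration of the target (9α-H, C11 β).

Step 8
Reactants: 11 [(1R)-3-methoxy-2,5,5-trimethyl-1,4,5,6,7,8-hexahydronaphthalen-1-yl]methanol
Product: 12 (9S)-7,7-ethylenedioxy-15-nordrim-5(10)-en-11-ol, C8 epimers
Conditions: HOCH2CH2OH, p-TsOH·H2O (cat.), THF, 0 °C to rt
Reagents that add atoms: ethylene glycol, OCCO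
Why: Acid-catalysed exchange of the enol ether (C-protonation at C8, capture of the oxocarbenium ion by the diol, loss of methanol) gives the dioxolane under conditions mild enough to keep the C5=C10 alkene out of conjugation, and it removes the only other alkene that could react with a carbenoid.

Step 9
Reactants: 12 (9S)-7,7-ethylenedioxy-15-nordrim-5(10)-en-11-ol, C8 epimers
Product: 13 (9S)-7,7-ethylenedioxy-5β,15-cyclodriman-11-ol, C8 epimers
Conditions: Et2Zn (4 equiv), CH2I2 (8 equiv), CH2Cl2, −10 °C to rt
Reagents that add atoms: diiodomethane, ICI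
Why: Et2Zn first turns the C11 hydroxyl into an ethylzinc alkoxide, and the iodomethylzinc carbenoid formed from Et2Zn and CH2I2 binds to it and transfers CH2 to the C5=C10 alkene through the concerted butterfly transition state of the Simmons–Smith reaction. The closest known reaction type is the hydroxyl-directed Simmons–Smith cyclopropanation of a homoallylic alcohol whose tetrasubstituted ring-fusion alkene comes from a Birch reduction. The three-membered ring closes by a concerted, suprafacial [2+1] methylene transfer in which C10–C15 and C5–C15 form together, so the cyclopropane is necessarily cis-fused to rings A and B. The new stereocentres C5 and C10 are both fixed by the face of delivery, which is dictated by the resolved C9 centre: its CH2O–Zn arm sits pseudo-axially on the β face next to C10, so CH2 arrives on that face and C15 ends cis to C11. The step needs facial selectivity and chemoselectivity; the alkoxide tether secures the first, and the second follows because the electron-rich C5=C10 alkene is the only alkene left after ketalisation, while the dioxolane presents one oxygen to each face and cannot bias the delivery.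

Step 10
Reactants: 13 (9S)-7,7-ethylenedioxy-5β,15-cyclodriman-11-ol, C8 epimers
Product: 15 11-hydroxydrim-5-en-7-one with 8α-methyl (8β-H), 9α-H and 10β-methyl, via cyclopropyl ketone 14 (not isolated)
Conditions: 3 M HCl, THF, 60 °C
Reagents that add atoms: water, O
Why: Hydrolysis of the dioxolane frees the C7 ketone, whose enol towards C6 is a vinylcyclopropane that is protonated at C15 with rupture of the C5–C15 bond (the cyclopropane bond aligned with the enol π system), the known acid opening of a β,γ-cyclopropyl ketone to an angular methyl enone, while C8 equilibrates to the equatorial α-methyl epimer.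

Step 11
Reactants: 15 11-hydroxydrim-5-en-7-one with 8α-methyl, 9α-H and 10β-methyl
Product: 17 11-hydroxy-5α-driman-7-one with 8α-methyl, via dilithium enolate alkoxide 16 (not isolated)
Conditions: Li, NH3(l), THF, t-BuOH (1 equiv), −78 °C; then solid NH4Cl
Reagents that add atoms: none
Why: Dissolving-metal reduction of the enone should protonate the C5 carbanion axially on the α face, opposite the angular methyl, to give the trans-fused decalin (5α-H), as is general for octalones of this type.

Step 12
Reactants: 17 11-hydroxy-5α-driman-7-one with 8α-methyl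
Product: 18 5α-drimane-7α,11-diol with 8α-methyl (axial 7-hydroxyl)
Conditions: LiBH(s-Bu)3, THF, −78 °C; then NaOH, H2O2, 0 °C
Reagents that add atoms: none
Why: The bulky trialkylborohydride attacks the C7 ketone along the equatorial trajectory and should give the axial 7α-alcohol, the epimer whose C–O bond is anti-periplanar to the axial 8β-H.

Step 13
Reactants: 19 caffeic acid
Product: 21 (E)-3-[3,4-bis(tert-butyldimethylsilyloxy)phenyl]prop-2-enoic acid, via tris-silylated caffeate 20 (not isolated)
Conditions: t-BuMe2SiCl, imidazole, DMF, rt; then K2CO3, MeOH/THF/H2O, rt; citric acid work-up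
Reagents that add atoms: tert-butyldimethylsilyl chloride, CC(C)(C)[Si](C)(C)Cl
Why: Exhaustive silylation followed by selective cleavage of the labile silyl ester is the standard way to mask the catechol of a hydroxycinnamic acid while keeping the E-alkene and freeing the carboxylic acid.

Step 14
Reactants: 18 5α-drimane-7α,11-diol with 8α-methyl, 21 (E)-3-[3,4-bis(tert-butyldimethylsilyloxy)phenyl]prop-2-enoic acid
Product: 22 7α-hydroxy-5α-driman-11-yl (E)-3-[3,4-bis(tert-butyldimethylsilyloxy)phenyl]prop-2-enoate with 8α-methyl
Conditions: 1-ethyl-3-(3-dimethylaminopropyl)carbodiimide hydrochloride, DMAP, CH2Cl2, 0 °C to rt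
Reagents that add atoms: none
Why: Carbodiimide/DMAP coupling (Steglich esterification) should acylate the primary C11 hydroxyl selectively, because the axial secondary 7α-hydroxyl is shielded by the C8 methyl and the syn-axial hydrogens at C5 and C9.

Step 15
Reactants: 22 7α-hydroxy-5α-driman-11-yl (E)-3-[3,4-bis(tert-butyldimethylsilyloxy)phenyl]prop-2-enoate
Product: 24 drim-7-en-11-yl (E)-3-[3,4-bis(tert-butyldimethylsilyloxy)phenyl]prop-2-enoate (5α-H, 9α-H, 10β-methyl), via 7α-dichlorophosphate 23 (not isolated)
Conditions: POCl3, pyridine, 0 to 60 °C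
Reagents that add atoms: none
Why: The axial 7α-dichlorophosphate undergoes anti-periplanar E2 elimination with pyridine, and of the two trans-diaxial hydrogens the 8β-H is tertiary and faces one syn-axial methyl whereas the 6β-H lies between the axial methyls on C4 and C10, so the more substituted C7=C8 alkene should form.

Step 16
Reactants: 24 drim-7-en-11-yl (E)-3-[3,4-bis(tert-butyldimethylsilyloxy)phenyl]prop-2-enoate
Product: 25 drim-7-en-11-yl (E)-3-(3,4-dihydroxyphenyl)prop-2-enoate, (5S,9S,10S), CNP0265201.1
Conditions: Et3N·3HF, THF, rt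
Reagents that add atoms: none
Why: Fluoride cleaves the two aryl silyl ethers under non-basic conditions that leave the cinnamate ester, its E-alkene and the trisubstituted ring alkene untouched.

**Compound list**

1 | methyl 3-methoxy-2-methylbenzoate | COC(=O)c1cccc(OC)c1C | starting material
2 | methyl 6-bromo-3-methoxy-2-methylbenzoate | COC(=O)c1c(Br)ccc(OC)c1C | intermediate
3 | 5-bromo-2-methylpent-2-ene | CC(C)=CCCBr | starting material
4 | (4-methylpent-3-en-1-yl)zinc bromide | CC(C)=CCC[Zn]Br | intermediate
5 | methyl 3-methoxy-2-methyl-6-(4-methylpent-3-en-1-yl)benzoate | COC(=O)c1c(CCC=C(C)C)ccc(OC)c1C | intermediate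
6 | methyl 3-methoxy-2,5,5-trimethyl-5,6,7,8-tetrahydronaphthalene-1-carboxylate | COC(=O)c1c(C)c(OC)cc2c1CCCC2(C)C | intermediate
7 | 3-methoxy-2,5,5-trimethyl-5,6,7,8-tetrahydronaphthalene-1-carboxylic acid | COc1cc2c(c(C(=O)O)c1C)CCCC2(C)C | intermediate
8 | dilithium salt of the Birch dianion (carboxylate enolate at C9, C6 already protonated) | [Li+].[Li+].[O-]C([O-])=C1C(C)=C(OC)CC2=C1CCCC2(C)C | intermediate
9 | racemic 3-methoxy-2,5,5-trimethyl-1,4,5,6,7,8-hexahydronaphthalene-1-carboxylic acid | COC1=C(C)C(C(=O)O)C2=C(C1)C(C)(C)CCC2 | intermediate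
10 | racemic (3-methoxy-2,5,5-trimethyl-1,4,5,6,7,8-hexahydronaphthalen-1-yl)methanol | COC1=C(C)C(CO)C2=C(C1)C(C)(C)CCC2 | intermediate
11 | [(1R)-3-methoxy-2,5,5-trimethyl-1,4,5,6,7,8-hexahydronaphthalen-1-yl]methanol (9α-H, C11 β in drimane terms) | COC1=C(C)[C@H](CO)C2=C(C1)C(C)(C)CCC2 | intermediate
12 | (9S)-7,7-ethylenedioxy-15-nordrim-5(10)-en-11-ol, C8 epimers (key-step precursor) | CC1[C@H](CO)C2=C(CC13OCCO3)C(C)(C)CCC2 | intermediate
13 | (9S)-7,7-ethylenedioxy-5β,15-cyclodriman-11-ol, C8 epimers (cyclopropane C5–C15–C10 on the β face, cis to C11; key-step product) | CC1[C@H](CO)[C@]23C[C@@]2(CC14OCCO4)C(C)(C)CCC3 | intermediate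
14 | (9S)-11-hydroxy-5β,15-cyclodriman-7-one, C8 epimers | CC1[C@H](CO)[C@]23C[C@@]2(CC1=O)C(C)(C)CCC3 | intermediate
15 | 11-hydroxydrim-5-en-7-one with 8α-methyl (8β-H), 9α-H, 10β-methyl | C[C@@H]1C(=O)C=C2C(C)(C)CCC[C@]2(C)[C@H]1CO | intermediate
16 | dilithium C6=C7 enolate and C11 alkoxide of 17 (5α-H) | [Li+].[Li+].C[C@@H]1C([O-])=C[C@H]2C(C)(C)CCC[C@]2(C)[C@H]1C[O-] | intermediate
17 | 11-hydroxy-5α-driman-7-one with 8α-methyl, 9α-H, 10β-methyl | C[C@@H]1C(=O)C[C@H]2C(C)(C)CCC[C@]2(C)[C@H]1CO | intermediate
18 | 5α-drimane-7α,11-diol with 8α-methyl (7-hydroxyl axial, cis to the C8 methyl) | C[C@@H]1[C@H](O)C[C@H]2C(C)(C)CCC[C@]2(C)[C@H]1CO | intermediate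
19 | caffeic acid, (E)-3-(3,4-dihydroxyphenyl)prop-2-enoic acid | O=C(O)/C=C/c1ccc(O)c(O)c1 | starting material
20 | tert-butyldimethylsilyl (E)-3-[3,4-bis(tert-butyldimethylsilyloxy)phenyl]prop-2-enoate | CC(C)(C)[Si](C)(C)OC(=O)/C=C/c1ccc(O[Si](C)(C)C(C)(C)C)c(O[Si](C)(C)C(C)(C)C)c1 | intermediate
21 | (E)-3-[3,4-bis(tert-butyldimethylsilyloxy)phenyl]prop-2-enoic acid | O=C(O)/C=C/c1ccc(O[Si](C)(C)C(C)(C)C)c(O[Si](C)(C)C(C)(C)C)c1 | intermediate
22 | 7α-hydroxy-5α-driman-11-yl (E)-3-[3,4-bis(tert-butyldimethylsilyloxy)phenyl]prop-2-enoate with 8α-methyl | C[C@@H]1[C@H](O)C[C@H]2C(C)(C)CCC[C@]2(C)[C@H]1COC(=O)/C=C/c1ccc(O[Si](C)(C)C(C)(C)C)c(O[Si](C)(C)C(C)(C)C)c1 | intermediate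
23 | 7α-dichlorophosphate of 22 | C[C@@H]1[C@H](OP(=O)(Cl)Cl)C[C@H]2C(C)(C)CCC[C@]2(C)[C@H]1COC(=O)/C=C/c1ccc(O[Si](C)(C)C(C)(C)C)c(O[Si](C)(C)C(C)(C)C)c1 | intermediate
24 | drim-7-en-11-yl (E)-3-[3,4-bis(tert-butyldimethylsilyloxy)phenyl]prop-2-enoate (5α-H, 9α-H, 10β-methyl) | CC1=CC[C@H]2C(C)(C)CCC[C@]2(C)[C@H]1COC(=O)/C=C/c1ccc(O[Si](C)(C)C(C)(C)C)c(O[Si](C)(C)C(C)(C)C)c1 | intermediate
25 | (5S,9S,10S)-drim-7-en-11-yl (E)-3-(3,4-dihydroxyphenyl)prop-2-enoate, CNP0265201.1 | CC1=CC[C@H]2C(C)(C)CCC[C@]2(C)[C@H]1COC(=O)/C=C/c1ccc(O)c(O)c1 | target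

**Step count**

Total step count: 16. Longest linear sequence: 15 steps (steps 1–12 and 14–16, from 1 to 25); step 13 is a one-step side branch.

**Steps most likely to fail, with fallbacks**

1. Step 9. What may go wrong: slow methylene transfer to the tetrasubstituted alkene flanked by the C4 quaternary carbon, so that ZnI2-induced opening of the dioxolane and migration of the double bond set in before conversion is complete. Fallback: deliver the one-carbon unit from C11 by a silicon-tethered radical instead of a carbenoid. From 12, BrCH2SiMe2Cl and Et3N in CH2Cl2 give the (bromomethyl)dimethylsilyl ether F1. Bu3SnH and AIBN (benzene, 80 °C, slow addition) should then close the six-membered oxasilacycle F2 by 6-exo attack of the α-silyl radical on C10 from the tethered β face, the C5 radical taking hydrogen on the α face. n-Bu4NF in DMF at 70 °C cleaves the C15–Si and O–Si bonds and leaves C15 as the methyl group in the ketal alcohol F3. 1 M HCl in THF removes the dioxolane, and the route is rejoined at 17, with compounds 13–16 bypassed.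

2. Step 7. What may go wrong: weak discrimination of the enantiomers by the lipase, because the two ring carbons flanking C9 are both sp2 and of similar size, so the recovered alcohol is not enantiopure at a workable conversion. Fallback: resolution through covalent diastereomers. From racemic 10, esterification with (S)-naproxen (DCC, DMAP, CH2Cl2) gives the diastereomeric esters, the naproxen ester of the (R)-alcohol F4 and the naproxen ester of the (S)-alcohol F5. After separation by crystallisation or chromatography, LiOH in THF/MeOH/H2O cleaves F4, and the route is rejoined at 11.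

3. Step 15. What may go wrong: loss of regiocontrol in the elimination (proton removal at C6, or ionisation of the phosphate with rearrangement), giving alkene isomers that are hard to separate this late. Fallback: fix the alkene position as an enol triflate and remove the oxygen reductively. From 17, with step 12 omitted, esterification with 21 (carbodiimide, DMAP) gives the keto ester F6. Tf2O and 2,6-di-tert-butyl-4-methylpyridine in CH2Cl2 at 0 °C should give the more substituted C7=C8 enol triflate F7. Pd(OAc)2 and PPh3 with HCO2H and n-Bu3N in DMF at 60 °C (zerovalent palladium formed in the flask) replace the triflate by hydrogen, and the route is rejoined at 24.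

**Further compounds**

F1 | step 9 | (bromomethyl)dimethylsilyl ether of 12 at O11, C8 epimers | CC1[C@H](CO[Si](C)(C)CBr)C2=C(CC13OCCO3)C(C)(C)CCC2
F2 | step 9 | cyclic silyl ether C11–O–SiMe2–C15H2–C10 of 7,7-ethylenedioxy-5α-drimane (C15 β, 5α-H), C8 epimers | CC1C2(OCCO2)C[C@H]3C(C)(C)CCC[C@@]34C[Si](C)(C)OC[C@H]41
F3 | step 9 | 7,7-ethylenedioxy-5α-driman-11-ol (9α-H, 10β-methyl), C8 epimers | CC1C2(OCCO2)C[C@H]3C(C)(C)CCC[C@]3(C)[C@H]1CO
F4 | step 7 | (S)-naproxen ester of the (R)-alcohol 11 | COC1=C(C)[C@H](COC(=O)[C@@H](C)c2ccc3cc(OC)ccc3c2)C4=C(C1)C(C)(C)CCC4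
F5 | step 7 | (S)-naproxen ester of the (S)-alcohol | COC1=C(C)[C@@H](COC(=O)[C@@H](C)c2ccc3cc(OC)ccc3c2)C4=C(C1)C(C)(C)CCC4
F6 | step 15 | 7-oxo-5α-driman-11-yl (E)-3-[3,4-bis(tert-butyldimethylsilyloxy)phenyl]prop-2-enoate with 8α-methyl | C[C@@H]1C(=O)C[C@H]2C(C)(C)CCC[C@]2(C)[C@H]1COC(=O)/C=C/c1ccc(O[Si](C)(C)C(C)(C)C)c(O[Si](C)(C)C(C)(C)C)c1
F7 | step 15 | 7-(trifluoromethanesulfonyloxy)drim-7-en-11-yl (E)-3-[3,4-bis(tert-butyldimethylsilyloxy)phenyl]prop-2-enoate | CC1=C(OS(=O)(=O)C(F)(F)F)C[C@H]2C(C)(C)CCC[C@]2(C)[C@H]1COC(=O)/C=C/c1ccc(O[Si](C)(C)C(C)(C)C)c(O[Si](C)(C)C(C)(C)C)c1
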